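**Plan**

1. Retrosynthesis: ring C of the flavanone (rings A, C, B; the flavone is rings D, E, F) is opened at O1–C2 and C4–C4a, giving free phloroglucinol (ring A) and an (E)-cinnamoyl chloride; the alkene is cut back to an aldehyde (Knoevenagel–Doebner), and the biaryl bond C2'(ring B)–C6(ring D) to a 6-iodoflavone and an arylboronate (Suzuki–Miyaura).
2. Forward: rings D, E, F are bought as apigenin, benzylated and iodinated at C6; ring B comes from 2-bromo-3-hydroxy-4-methoxybenzaldehyde; the biaryl is joined, the side chain is extended to the acid chloride, then ring A is attached and ring C closed in one flask; five benzyl ethers are removed last.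
3. Enabling feature: ring A is an unsubstituted phloroglucinol, so C4a is one of three equivalent C–H carbons, each lying between two OH groups. It can be acylated at carbon without protection or regiocontrol; one neighbouring OH becomes O1, the other remains as the 5-OH chelated to C4=O and makes closure of ring C effectively irreversible.
4. Stereochemistry: C2 (S) is the only stereocentre; it is set in the key step by a cinchona-thiourea-controlled oxa-Michael addition of the ring A hydroxyl to the E-enone and is not touched by the neutral final hydrogenolysis.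

Key step: step 10

Remark on the chemistry (assumption): the bond C2'(ring B)–C6(ring D) carries four ortho substituents and may be a stereogenic axis; the target structure defines only C2, so the axis is not controlled and both rotamers are accepted.

**Route**

Step 1
Reactants: 1 apigenin
Product: 2 7-(benzyloxy)-2-[4-(benzyloxy)phenyl]-5-hydroxy-4H-chromen-4-one
Conditions: BnBr (2.1 equiv), K2CO3, DMF, rt
Reagents that add atoms: benzyl bromide, BrCc1ccccc1
Why: Williamson etherification: K2CO3 deprotonates the acidic 7-OH and 4'-OH, while the 5-OH, hydrogen-bonded to the C4 carbonyl, is far less nucleophilic and stays free.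

Step 2
Reactants: 2 7-(benzyloxy)-2-[4-(benzyloxy)phenyl]-5-hydroxy-4H-chromen-4-one
Product: 3 7-(benzyloxy)-2-[4-(benzyloxy)phenyl]-5-hydroxy-6-iodo-4H-chromen-4-one
Conditions: benzyltrimethylammonium dichloroiodate (1.1 equiv), CaCO3, CH2Cl2/MeOH, rt
Reagents that add atoms: benzyltrimethylammonium dichloroiodate, C[N+](C)(C)Cc1ccccc1.Cl[I-]Cl
Why: Electrophilic aromatic iodination: with the dichloroiodate reagent 5-hydroxy-7-alkoxyflavones are attacked ortho to the free chelated 5-OH, at C6 of ring D, and CaCO3 traps the HCl so that the benzyl ethers survive.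

Step 3
Reactants: 3 7-(benzyloxy)-2-[4-(benzyloxy)phenyl]-5-hydroxy-6-iodo-4H-chromen-4-one
Product: 4 5,7-bis(benzyloxy)-2-[4-(benzyloxy)phenyl]-6-iodo-4H-chromen-4-one
Conditions: BnBr (1.5 equiv), K2CO3, KI (cat.), DMF, 70 °C
Reagents that add atoms: benzyl bromide, BrCc1ccccc1
Why: Williamson etherification under more forcing conditions caps the hindered, chelated 5-OH, so that no free phenol next to the iodide slows the later cross-coupling.

Step 4
Reactants: 5 2-bromo-3-hydroxy-4-methoxybenzaldehyde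
Product: 6 2-bromo-3,4-dihydroxybenzaldehyde
Conditions: BBr3 (3 equiv), CH2Cl2, −78 °C to rt; then H2O
Reagents that add atoms: none
Why: Lewis-acid cleavage of the aryl methyl ether with BBr3 (O-demethylation) frees the catechol; the aldehyde and the aryl bromide should tolerate the reagent at low temperature.

Step 5
Reactants: 6 2-bromo-3,4-dihydroxybenzaldehyde
Product: 7 3,4-bis(benzyloxy)-2-bromobenzaldehyde
Conditions: BnBr (2.3 equiv), K2CO3, DMF, 50 °C
Reagents that add atoms: benzyl bromide, BrCc1ccccc1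
Why: Double Williamson etherification protects the catechol with the same group as on the flavone, so that one hydrogenolysis removes all benzyl ethers at the end.

Step 6
Reactants: 7 3,4-bis(benzyloxy)-2-bromobenzaldehyde
Product: 8 3,4-bis(benzyloxy)-2-(4,4,5,5-tetramethyl-1,3,2-dioxaborolan-2-yl)benzaldehyde
Conditions: B2pin2 (1.5 equiv), PdCl2(dppf) (5 mol%), KOAc (3 equiv), 1,4-dioxane, 90 °C
Reagents that add atoms: bis(pinacolato)diboron, CC1(C)OB(OC1(C)C)B1OC(C)(C)C(C)(C)O1
Why: Miyaura borylation: the ortho-formyl group speeds oxidative addition of the hindered bromide to zerovalent palladium, and KOAc is too weak a base to trigger Suzuki homocoupling of the product.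

Step 7
Reactants: 4 5,7-bis(benzyloxy)-2-[4-(benzyloxy)phenyl]-6-iodo-4H-chromen-4-one; 8 3,4-bis(benzyloxy)-2-(4,4,5,5-tetramethyl-1,3,2-dioxaborolan-2-yl)benzaldehyde
Product: 9 3,4-bis(benzyloxy)-2-{5,7-bis(benzyloxy)-2-[4-(benzyloxy)phenyl]-4-oxo-4H-chromen-6-yl}benzaldehyde
Conditions: Pd(OAc)2 (5 mol%), SPhos (10 mol%), K3PO4 (3 equiv), PhMe/H2O 10:1, 100 °C
Reagents that add atoms: none
Why: Suzuki–Miyaura coupling: SPhos, a bulky electron-rich biarylphosphine suited to biaryls with four ortho substituents, should allow oxidative addition of the electron-rich iodide and transmetalation of the hindered boronate, joining C2' of ring B to C6 of ring D.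

Step 8
Reactants: 9 3,4-bis(benzyloxy)-2-{5,7-bis(benzyloxy)-2-[4-(benzyloxy)phenyl]-4-oxo-4H-chromen-6-yl}benzaldehyde; 10 malonic acid
Product: 11 (2E)-3-(3,4-bis(benzyloxy)-2-{5,7-bis(benzyloxy)-2-[4-(benzyloxy)phenyl]-4-oxo-4H-chromen-6-yl}phenyl)prop-2-enoic acid
Conditions: pyridine, piperidine (0.1 equiv), 90 °C
Reagents that add atoms: none
Why: Knoevenagel–Doebner condensation: the piperidine-catalysed condensation with malonic acid is followed by decarboxylation in hot pyridine and should give the E-acid as the thermodynamic alkene.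

Step 9
Reactants: 11 (2E)-3-(3,4-bis(benzyloxy)-2-{5,7-bis(benzyloxy)-2-[4-(benzyloxy)phenyl]-4-oxo-4H-chromen-6-yl}phenyl)prop-2-enoic acid
Product: 12 (2E)-3-(3,4-bis(benzyloxy)-2-{5,7-bis(benzyloxy)-2-[4-(benzyloxy)phenyl]-4-oxo-4H-chromen-6-yl}phenyl)prop-2-enoyl chloride
Conditions: (COCl)2 (1.5 equiv), DMF (cat.), CH2Cl2, 0 °C to rt; evaporate
Reagents that add atoms: oxalyl chloride, O=C(Cl)C(Cl)=O
Why: Acid chloride formation through the Vilsmeier-type chloroiminium salt from oxalyl chloride and DMF; all by-products are gases, so the crude chloride can be used directly with its E geometry intact.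

Step 10
Reactants: 12 (2E)-3-(3,4-bis(benzyloxy)-2-{5,7-bis(benzyloxy)-2-[4-(benzyloxy)phenyl]-4-oxo-4H-chromen-6-yl}phenyl)prop-2-enoyl chloride; 13 phloroglucinol (anhydrous, 1.2 equiv)
Product: 15 (2S)-2-(3,4-bis(benzyloxy)-2-{5,7-bis(benzyloxy)-2-[4-(benzyloxy)phenyl]-4-oxo-4H-chromen-6-yl}phenyl)-5,7-dihydroxy-2,3-dihydro-4H-chromen-4-one, via trihydroxychalcone 14 (not isolated)
Conditions: HFIP/CH2Cl2 4:1, 0 °C to rt; evaporate, strip with PhMe; then the N-[3,5-bis(trifluoromethyl)phenyl]thiourea of 9-amino-9-deoxyepiquinidine or 9-amino-9-deoxyepiquinine (20 mol%, one pseudoenantiomer, chosen for the required face), PhMe/THF 10:1, −20 °C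
Reagents that add atoms: none
Why: In HFIP the acid chloride 12 is activated by hydrogen bonding to chloride and acylates a ring carbon of phloroglucinol 13 (Friedel–Crafts acylation, forming C4–C4a), after which HCl and solvent are evaporated to leave chalcone 14. The bifunctional cinchona thiourea then deprotonates the acidic ortho-hydroxyl of the 2,4,6-trihydroxyphenyl ketone with its quinuclidine nitrogen, binds the enone carbonyl through the thiourea and delivers the phenoxide to C2 (intramolecular oxa-Michael addition, forming O1–C2); the closest known reaction types are the HFIP-promoted acylation of electron-rich arenes by acid chlorides and the cinchona-catalysed cyclisation of 2'-hydroxychalcones to flavanones. Ring C closes in the 6-endo-trig mode. C2 is set under catalyst control: the chiral ion pair should direct oxygen to the Si face of C2 of the E-enone, which corresponds to the 2S configuration. The step needs C-acylation at the acyl carbon in preference to O-acylation and to conjugate addition at C2, and a kinetically controlled ring closure; the first is secured by the carbon nucleophilicity of the phloroglucinol ring (three equivalent C–H positions, each between two OH groups), the hard acylium-like electrophile and the damped oxygen nucleophilicity in HFIP, the second by the remaining ortho-hydroxyl, which ends as the 5-OH chelated to the C4 carbonyl and should make the retro-reaction slow at −20 °C.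

Step 11
Reactants: 15 (2S)-2-(3,4-bis(benzyloxy)-2-{5,7-bis(benzyloxy)-2-[4-(benzyloxy)phenyl]-4-oxo-4H-chromen-6-yl}phenyl)-5,7-dihydroxy-2,3-dihydro-4H-chromen-4-one
Product: 16 (2S)-2-{2-[5,7-dihydroxy-2-(4-hydroxyphenyl)-4-oxo-4H-chromen-6-yl]-3,4-dihydroxyphenyl}-5,7-dihydroxy-2,3-dihydro-4H-chromen-4-one (CNP0285181.1)
Conditions: H2 (1 atm), 10% Pd/C, EtOAc/MeOH 1:1, rt; stopped after uptake of five equivalents of H2
Reagents that add atoms: none
Why: Hydrogenolysis of the five benzyl ethers over Pd/C in neutral medium, which leaves the base-labile C2 stereocentre untouched and, if stopped at the calculated uptake, should spare the benzylic C2–O1 bond of ring C and the C2=C3 bond of ring E.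

**Compound list**

1 | apigenin, 5,7-dihydroxy-2-(4-hydroxyphenyl)-4H-chromen-4-one | O=c1cc(-c2ccc(O)cc2)oc2cc(O)cc(O)c12 | starting material
2 | 7-(benzyloxy)-2-[4-(benzyloxy)phenyl]-5-hydroxy-4H-chromen-4-one | O=c1cc(-c2ccc(OCc3ccccc3)cc2)oc2cc(OCc3ccccc3)cc(O)c12 | intermediate
3 | 7-(benzyloxy)-2-[4-(benzyloxy)phenyl]-5-hydroxy-6-iodo-4H-chromen-4-one | O=c1cc(-c2ccc(OCc3ccccc3)cc2)oc2cc(OCc3ccccc3)c(I)c(O)c12 | intermediate
4 | 5,7-bis(benzyloxy)-2-[4-(benzyloxy)phenyl]-6-iodo-4H-chromen-4-one | O=c1cc(-c2ccc(OCc3ccccc3)cc2)oc2cc(OCc3ccccc3)c(I)c(OCc3ccccc3)c12 | intermediate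
5 | 2-bromo-3-hydroxy-4-methoxybenzaldehyde | O=Cc1ccc(OC)c(O)c1Br | starting material
6 | 2-bromo-3,4-dihydroxybenzaldehyde | O=Cc1ccc(O)c(O)c1Br | intermediate
7 | 3,4-bis(benzyloxy)-2-bromobenzaldehyde | O=Cc1ccc(OCc2ccccc2)c(OCc2ccccc2)c1Br | intermediate
8 | 3,4-bis(benzyloxy)-2-(4,4,5,5-tetramethyl-1,3,2-dioxaborolan-2-yl)benzaldehyde | O=Cc1ccc(OCc2ccccc2)c(OCc2ccccc2)c1B1OC(C)(C)C(C)(C)O1 | intermediate
9 | 3,4-bis(benzyloxy)-2-{5,7-bis(benzyloxy)-2-[4-(benzyloxy)phenyl]-4-oxo-4H-chromen-6-yl}benzaldehyde | O=Cc1ccc(OCc2ccccc2)c(OCc2ccccc2)c1-c1c(OCc2ccccc2)cc2oc(-c3ccc(OCc4ccccc4)cc3)cc(=O)c2c1OCc1ccccc1 | intermediate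
10 | malonic acid | OC(=O)CC(=O)O | starting material
11 | (2E)-3-(3,4-bis(benzyloxy)-2-{5,7-bis(benzyloxy)-2-[4-(benzyloxy)phenyl]-4-oxo-4H-chromen-6-yl}phenyl)prop-2-enoic acid | OC(=O)/C=C/c1ccc(OCc2ccccc2)c(OCc2ccccc2)c1-c1c(OCc2ccccc2)cc2oc(-c3ccc(OCc4ccccc4)cc3)cc(=O)c2c1OCc1ccccc1 | intermediate
12 | (2E)-3-(3,4-bis(benzyloxy)-2-{5,7-bis(benzyloxy)-2-[4-(benzyloxy)phenyl]-4-oxo-4H-chromen-6-yl}phenyl)prop-2-enoyl chloride | O=C(Cl)/C=C/c1ccc(OCc2ccccc2)c(OCc2ccccc2)c1-c1c(OCc2ccccc2)cc2oc(-c3ccc(OCc4ccccc4)cc3)cc(=O)c2c1OCc1ccccc1 | intermediate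
13 | phloroglucinol, benzene-1,3,5-triol | Oc1cc(O)cc(O)c1 | starting material
14 | (2E)-3-(3,4-bis(benzyloxy)-2-{5,7-bis(benzyloxy)-2-[4-(benzyloxy)phenyl]-4-oxo-4H-chromen-6-yl}phenyl)-1-(2,4,6-trihydroxyphenyl)prop-2-en-1-one | O=C(/C=C/c1ccc(OCc2ccccc2)c(OCc2ccccc2)c1-c1c(OCc2ccccc2)cc2oc(-c3ccc(OCc4ccccc4)cc3)cc(=O)c2c1OCc1ccccc1)c1c(O)cc(O)cc1O | intermediate
15 | (2S)-2-(3,4-bis(benzyloxy)-2-{5,7-bis(benzyloxy)-2-[4-(benzyloxy)phenyl]-4-oxo-4H-chromen-6-yl}phenyl)-5,7-dihydroxy-2,3-dihydro-4H-chromen-4-one | O=C1C[C@@H](c2ccc(OCc3ccccc3)c(OCc3ccccc3)c2-c2c(OCc3ccccc3)cc3oc(-c4ccc(OCc5ccccc5)cc4)cc(=O)c3c2OCc2ccccc2)Oc2cc(O)cc(O)c21 | intermediate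
16 | (2S)-2-{2-[5,7-dihydroxy-2-(4-hydroxyphenyl)-4-oxo-4H-chromen-6-yl]-3,4-dihydroxyphenyl}-5,7-dihydroxy-2,3-dihydro-4H-chromen-4-one (CNP0285181.1) | O=C1C[C@@H](c2ccc(O)c(O)c2-c2c(O)cc3oc(-c4ccc(O)cc4)cc(=O)c3c2O)Oc2cc(O)cc(O)c21 | target

**Step count and risks**

Total step count: 11 steps. Longest linear sequence: 8 steps (steps 1, 2, 3, 7, 8, 9, 10, 11 from apigenin; the branch from 5 through steps 4, 5, 6 is equally long).

Steps most likely to fail:

1. Step 10. What may go wrong: O-acylation of phloroglucinol or conjugate arylation at C2 competing with C-acylation; ring closure without the catalyst in the acidic fluoroalcohol; a mismatch between the catalyst and one sense of the hindered biaryl axis. The last two would lower the facial selectivity at C2, and the sense of induction of the catalyst on this enone has to be confirmed on a model (the two pseudoenantiomers give opposite senses). Fallback: the one-flask annulation is given up and ring C is closed on an acceptor that carries an ester at C3 as activating group. It sets out from aldehyde 9 and comes back to the route at target 16. The purchased ketone 1-[2,4-bis(benzyloxy)-6-hydroxyphenyl]ethanone F1 is C-acylated as its dianion (LiN(SiMe3)2, THF, −78 °C, then di-tert-butyl dicarbonate; Claisen-type acylation) to tert-butyl 3-[2,4-bis(benzyloxy)-6-hydroxyphenyl]-3-oxopropanoate F2. Knoevenagel condensation of this ester with 9 (piperidine, AcOH, PhMe, molecular sieves) should give the alkylidene β-keto ester tert-butyl 2-[2,4-bis(benzyloxy)-6-hydroxybenzoyl]-3-(3,4-bis(benzyloxy)-2-{5,7-bis(benzyloxy)-2-[4-(benzyloxy)phenyl]-4-oxo-4H-chromen-6-yl}phenyl)prop-2-enoate F3. The cinchona thiourea of the series that delivers 2S (10 mol%, PhMe, −25 °C) closes ring C by oxa-Michael addition onto this doubly activated acceptor to the tert-butyl (2S)-4-oxochromane-3-carboxylate F4. TsOH in PhMe at 80 °C cleaves the tert-butyl ester and decarboxylates to (2S)-5,7-bis(benzyloxy)-2-(3,4-bis(benzyloxy)-2-{5,7-bis(benzyloxy)-2-[4-(benzyloxy)phenyl]-4-oxo-4H-chromen-6-yl}phenyl)-2,3-dihydro-4H-chromen-4-one F5, and hydrogenolysis under the conditions of step 11 removes seven benzyl groups to give 16.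

2. Step 7. What may go wrong: slow transmetalation at the junction with four ortho substituents, so that protodeboronation of the ortho-formyl boronate and reduction of the iodide take over. Fallback: the roles of the partners are reversed and the coupling is run as a Negishi reaction. It sets out from iodide 4 and bromide 7 (boronate 8 and step 6 are not needed) and comes back at aldehyde 9. Iodine–magnesium exchange on 4 (iPrMgCl·LiCl, THF, −40 °C) gives {5,7-bis(benzyloxy)-2-[4-(benzyloxy)phenyl]-4-oxo-4H-chromen-6-yl}magnesium chloride F6; ZnCl2 converts it into {5,7-bis(benzyloxy)-2-[4-(benzyloxy)phenyl]-4-oxo-4H-chromen-6-yl}zinc chloride F7, which tolerates the aldehyde of 7 and is coupled with it (Pd2(dba)3, SPhos, THF, 60 °C) to 9.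

3. Step 11. What may go wrong: over-reduction, namely hydrogenolysis of the benzylic C2–O1 bond of ring C or saturation of the C2=C3 bond of ring E, and stalling at the hindered benzyl ether on O5 of ring D. Fallback: reductive cleavage is replaced by Lewis-acid debenzylation with a cation scavenger. It sets out from 15 and comes back at 16: BCl3 (excess) and pentamethylbenzene in CH2Cl2 at −78 °C, then MeOH, should remove all five benzyl groups without hydrogen or a metal surface; no new compound arises (F0).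

**Further compounds**

F1 | step 10 | 1-[2,4-bis(benzyloxy)-6-hydroxyphenyl]ethanone (purchased) | CC(=O)c1c(O)cc(OCc2ccccc2)cc1OCc1ccccc1
F2 | step 10 | tert-butyl 3-[2,4-bis(benzyloxy)-6-hydroxyphenyl]-3-oxopropanoate | CC(C)(C)OC(=O)CC(=O)c1c(O)cc(OCc2ccccc2)cc1OCc1ccccc1
F3 | step 10 | tert-butyl 2-[2,4-bis(benzyloxy)-6-hydroxybenzoyl]-3-(3,4-bis(benzyloxy)-2-{5,7-bis(benzyloxy)-2-[4-(benzyloxy)phenyl]-4-oxo-4H-chromen-6-yl}phenyl)prop-2-enoate (alkene geometry not defined) | CC(C)(C)OC(=O)C(=Cc1ccc(OCc2ccccc2)c(OCc2ccccc2)c1-c1c(OCc2ccccc2)cc2oc(-c3ccc(OCc4ccccc4)cc3)cc(=O)c2c1OCc1ccccc1)C(=O)c1c(O)cc(OCc2ccccc2)cc1OCc1ccccc1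
F4 | step 10 | tert-butyl (2S)-5,7-bis(benzyloxy)-2-(3,4-bis(benzyloxy)-2-{5,7-bis(benzyloxy)-2-[4-(benzyloxy)phenyl]-4-oxo-4H-chromen-6-yl}phenyl)-4-oxochromane-3-carboxylate (C3 not defined) | O=C1C(C(=O)OC(C)(C)C)[C@@H](c2ccc(OCc3ccccc3)c(OCc3ccccc3)c2-c2c(OCc3ccccc3)cc3oc(-c4ccc(OCc5ccccc5)cc4)cc(=O)c3c2OCc2ccccc2)Oc2cc(OCc3ccccc3)cc(OCc3ccccc3)c21
F5 | step 10 | (2S)-5,7-bis(benzyloxy)-2-(3,4-bis(benzyloxy)-2-{5,7-bis(benzyloxy)-2-[4-(benzyloxy)phenyl]-4-oxo-4H-chromen-6-yl}phenyl)-2,3-dihydro-4H-chromen-4-one | O=C1C[C@@H](c2ccc(OCc3ccccc3)c(OCc3ccccc3)c2-c2c(OCc3ccccc3)cc3oc(-c4ccc(OCc5ccccc5)cc4)cc(=O)c3c2OCc2ccccc2)Oc2cc(OCc3ccccc3)cc(OCc3ccccc3)c21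
F6 | step 7 | {5,7-bis(benzyloxy)-2-[4-(benzyloxy)phenyl]-4-oxo-4H-chromen-6-yl}magnesium chloride | O=c1cc(-c2ccc(OCc3ccccc3)cc2)oc2cc(OCc3ccccc3)c([Mg]Cl)c(OCc3ccccc3)c12
F7 | step 7 | {5,7-bis(benzyloxy)-2-[4-(benzyloxy)phenyl]-4-oxo-4H-chromen-6-yl}zinc chloride | O=c1cc(-c2ccc(OCc3ccccc3)cc2)oc2cc(OCc3ccccc3)c([Zn]Cl)c(OCc3ccccc3)c12
F0 | step 11 | none | none
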